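The slowness of the tail struck me first: in Friday's run, the very flask asked about, the electrophile decayed at 0.261 h⁻¹ over the first 3.00 h, but between 12.0 h and 20.0 h at a slower 0.109 h⁻¹.

the same everywhere: electrophile 0.50 M
- Friday's: nucleophile 0.60 M; free base 0.50 M; the very flask that is asked about, followed so far
- Sunday's: nucleophile 0.30 M; free base 0.50 M; run made earlier
- flask: nucleophile 0.600 M; free base 0.500 M; time 2.0 d

| run | time / h | electrophile / % | target / % |
|---|---|---|---|
| Friday's | 3.00 | 45.7 | 16.5 |
| Friday's | 6.00 | 23.2 | 13.9 |
| Friday's | 10.0 | 12.0 | 10.4 |
| Friday's | 12.0 | 8.4 | 9.2 |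
| Friday's | 15.0 | 5.1 | 7.1 |
| Friday's | 20.0 | 3.5 | 3.9 |
| Sunday's | 1.33 | 83.0 | 8.2 |
| Sunday's | 4.00 | 60.1 | 7.7 |
| Sunday's | 6.00 | 48.4 | 7.4 |
| Sunday's | 10.0 | 36.2 | 4.0 |
| Sunday's | 15.0 | 26.9 | 3.8 |
| Sunday's | 20.0 | 23.4 | 2.5 |

(each reading ± 0.5 percentage points)

- part of the electrophile that has reacted at 2.0 d
- share of the unused nucleophile that is free and not bound as protonated nucleophile, at 2.0 d

- the earlier runs do not show how much of nucleophile is bound; that part of a forecast is a guess

I turned the settings by hand, one after the other. With nucleophile, I expected the decay constant to follow the charge, and Sunday's run, with 0.30 M against Friday's 0.60 M, gave 0.140 h⁻¹, so Friday's constant was twice Sunday's. Dividing Sunday's constant by its charge gave the quantity I carried on, a reading like the constants behind it, the decay constant per unit of free nucleophile, 0.467 L mol⁻¹ h⁻¹; multiplied by the free nucleophile, it gives a pseudo-first-order constant. I took the binding to protonated nucleophile as fast and bound nucleophile as idle, so Friday's tail read as 0.234 M of free nucleophile, a reading that carries the scatter of 0.5 percentage points.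

With time, I held the tail's decay constant from the electrophile's 3.5% at 20.0 h up to 2.0 d, which left 0.163%, so I committed to 99.8% reacted. With free base, I expected more of it to keep nucleophile free, but both runs held the same charge, and they do not show how much nucleophile is bound, so I put no number on the share free.

The forecast gave 99.3% reacted (98% to 99.9%), less than my figure, and 43% free (20% to 70%), saying of the latter: “This is a guess.” The flask gave 99.8% reacted and 73.3% free.

    nucleophile + acid set free ⇌ protonated nucleophile, settled at all times (K = 7500 L mol⁻¹)
    acid set free + free base ⇌ salt of the base, settled at all times (K = 22000 L mol⁻¹)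
    target ⇌ isomer of the product (K = 20.0, k = 3.90 × 10⁻⁵ s⁻¹)
    electrophile + target → side product (k = 3.40 × 10⁻⁴ L mol⁻¹ s⁻¹)
    electrophile + nucleophile → acid set free + target (k = 1.10 × 10⁻⁴ L mol⁻¹ s⁻¹)

At 2.00 d the flask held free nucleophile at 33% of its charge beside 0.0720 M of protonated nucleophile. The carried constant times that free amount gives 0.0922 h⁻¹, and the electrophile's fall in this flask from 2.09% at 1.00 d to 0.219% at 2.00 d gives 0.0940 h⁻¹. The neighbour flask with 2.0 M of free base held 42% of its nucleophile free at the asked time; the constant times the difference from this flask, taken as a rough estimate over the whole time, puts that neighbour's electrophile at 0.0681%, and it held 0.085%.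

(Readings and results were computed with made-up constants, and the scatter is random.)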